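**Plan**

- Retrosynthesis: (a) the epoxy-hydroxy-enone ring is traced back to a para-methoxyphenol (C6'–OH, C3'–OMe); (b) ring A is opened at C2–C3, so that C4 with its methyl group, C13–O and C3 becomes a 3-methyloxetane; (c) ring B is cut at C5–C6 and C9–C10 in one operation.
- Feature that allows (c): ring B is a cyclohexene whose C7=C8 double bond lies opposite the C5–C10 bond, so it is the adduct of the diene C6=C7–C8(CH3)=C9 and the alkene C5=C10. The trans H-5/CH3-10 pair maps onto an (E)-2-methyl-enoate with C1 as the ester carbon, and C11, exocyclic on C9, can carry the oxygen that ties it to C1.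
- Forward order: arene and C6 dienal are joined at C1'–C11; an ester tether C11–O–C1 is installed; the cycloaddition gives ring B plus a temporary trans-fused γ-lactone; the lactone becomes the C1=C2 vinyl group and O-11 is removed; a C2 carbanion opens the oxetane and closes ring A; the arene is then taken to quinone monoketal, epoxide and alcohol.
- Stereochemistry: C11 (temporary) from a CBS reduction; C5, C9 and C10 from C11 through the cycloaddition; C4 from the geometry of the oxetane opening; C1'/C2' from a tartrate-mediated epoxidation; C6' from hydride delivery on the epoxide face.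

Key step: step 14

Remark: drimane numbering is used for the decalin (C11 = CH2 on C9, C12 = CH3 on C8, C13 = CH2OH carbon on C4, C14 = CH3 on C4, C15 = CH3 on C10) and primed numbers for the oxygenated six-membered ring (C1' carries C11); Ar = 4-[(tert-butyldimethylsilyloxy)methyl]-5-methoxy-2-(methoxymethoxy)phenyl; the sense of induction assumed for the CBS catalyst (step 10) and the tartrate (step 23) can be inverted with the antipodal reagent if a test shows the opposite.

**Route**

Step 1
Reactants: 1 2,5-dihydroxybenzaldehyde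
Product: 2 2-hydroxy-5-(methoxymethoxy)benzaldehyde
Conditions: MOMCl (1.0 equiv), i-Pr2NEt, CH2Cl2, 0 °C
Reagents that add atoms: chloromethyl methyl ether, COCCl
Why: O-alkylation (MOM protection) should take place at the 5-hydroxyl only, because the 2-hydroxyl is held in a hydrogen bond to the aldehyde and is less nucleophilic.

Step 2
Reactants: 2 2-hydroxy-5-(methoxymethoxy)benzaldehyde
Product: 3 2-methoxy-5-(methoxymethoxy)benzaldehyde
Conditions: MeI, K2CO3, DMF, 40 °C
Reagents that add atoms: iodomethane, CI
Why: Williamson ether synthesis on the remaining phenol, which differentiates the two ring oxygens (C3'–OMe, C6'–OMOM) for the later oxidative dearomatisation.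

Step 3
Reactants: 3 2-methoxy-5-(methoxymethoxy)benzaldehyde
Product: 4 4-bromo-2-methoxy-5-(methoxymethoxy)benzaldehyde
Conditions: NBS, DMF, 23 °C
Reagents that add atoms: N-bromosuccinimide, O=C1CCC(=O)N1Br
Why: electrophilic aromatic bromination is expected para to the formyl group and ortho to the 5-alkoxy group, as in 2,5-dialkoxybenzaldehydes, and NBS in DMF generates no acid that would cleave the MOM ether.

Step 4
Reactants: 4 4-bromo-2-methoxy-5-(methoxymethoxy)benzaldehyde
Product: 5 [4-bromo-2-methoxy-5-(methoxymethoxy)phenyl]methanol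
Conditions: NaBH4, MeOH, 0 °C
Reagents that add atoms: none
Why: hydride reduction of the aldehyde, to which the aryl bromide and the MOM ether are inert.

Step 5
Reactants: 5 [4-bromo-2-methoxy-5-(methoxymethoxy)phenyl]methanol
Product: 6 {[4-bromo-2-methoxy-5-(methoxymethoxy)phenyl]methoxy}(tert-butyl)dimethylsilane (Ar–Br)
Conditions: TBSCl, imidazole, DMF, 23 °C
Reagents that add atoms: tert-butyldimethylsilyl chloride, CC(C)(C)[Si](C)(C)Cl
Why: silyl protection of the primary benzylic alcohol, which later becomes the C4' hydroxymethyl group.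

Step 6
Reactants: 7 (2E)-3-methylpent-2-en-4-yn-1-ol
Product: 8 (2E)-3-methylpenta-2,4-dien-1-ol
Conditions: H2 (1 atm), Pd/CaCO3 poisoned with Pb(OAc)2, quinoline, hexane–EtOAc, 23 °C
Reagents that add atoms: none
Why: partial hydrogenation of the terminal alkyne over poisoned palladium stops at the vinyl group and leaves the (E)-trisubstituted alkene untouched.

Step 7
Reactants: 8 (2E)-3-methylpenta-2,4-dien-1-ol
Product: 9 (2E)-3-methylpenta-2,4-dienal
Conditions: MnO2, CH2Cl2, 23 °C
Reagents that add atoms: none
Why: allylic oxidation with MnO2 stops at the aldehyde and keeps the (E)-geometry of the C8=C9 bond.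

Step 8
Reactants: 6 Ar–Br; 9 (2E)-3-methylpenta-2,4-dienal
Product: 11 rac-(2E)-1-Ar-3-methylpenta-2,4-dien-1-ol, via aryllithium 10 (not isolated)
Conditions: n-BuLi, THF, −78 °C; then 9, −78 °C; aq. NH4Cl
Reagents that add atoms: none
Why: bromine–lithium exchange (the ortho MOM ether stabilises the aryllithium) and 1,2-addition to the enal join C1' to C11; the uncontrolled carbinol centre is erased in step 9.

Step 9
Reactants: 11 rac-(2E)-1-Ar-3-methylpenta-2,4-dien-1-ol
Product: 12 (2E)-1-Ar-3-methylpenta-2,4-dien-1-one
Conditions: MnO2, CH2Cl2, 23 °C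
Reagents that add atoms: none
Why: MnO2 oxidation of a doubly activated (benzylic and allylic) alcohol.

Step 10
Reactants: 12 (2E)-1-Ar-3-methylpenta-2,4-dien-1-one
Product: 13 (1S,2E)-1-Ar-3-methylpenta-2,4-dien-1-ol
Conditions: (R)-2-methyl-CBS-oxazaborolidine (0.2 equiv), catecholborane, PhMe, −78 °C
Reagents that add atoms: none
Why: Corey–Bakshi–Shibata reduction, in which the ortho-substituted aryl group is assumed to act as the large and the planar dienyl group as the small substituent, so that the (R)-catalyst should give the (S)-carbinol at C11, the only centre set by a chiral reagent before the key step.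

Step 11
Reactants: 13 (1S,2E)-1-Ar-3-methylpenta-2,4-dien-1-ol; 14 2-(diethoxyphosphoryl)propanoic acid
Product: 15 (1S,2E)-1-Ar-3-methylpenta-2,4-dien-1-yl 2-(diethoxyphosphoryl)propanoate (both epimers at the phosphorus-bearing carbon)
Conditions: DCC, DMAP (cat.), CH2Cl2, 0 °C
Reagents that add atoms: none
Why: Steglich esterification installs the tether oxygen–C1 bond under neutral conditions that should not ionise the benzylic dienyl alcohol, with retention at C11.

Step 12
Reactants: 16 (3-methyloxetan-3-yl)methanol
Product: 17 3-methyloxetane-3-carbaldehyde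
Conditions: TEMPO (cat.), PhI(OAc)2, CH2Cl2, 23 °C
Reagents that add atoms: none
Why: TEMPO-catalysed oxidation of a primary alcohol to a non-enolisable aldehyde under conditions that leave the oxetane closed.

Step 13
Reactants: 15 phosphonate ester; 17 3-methyloxetane-3-carbaldehyde
Product: 18 (1S,2E)-1-Ar-3-methylpenta-2,4-dien-1-yl (2E)-2-methyl-3-(3-methyloxetan-3-yl)prop-2-enoate
Conditions: LiCl, DBU, MeCN, 0 → 23 °C
Reagents that add atoms: none
Why: Horner–Wadsworth–Emmons olefination of an α-methyl phosphonate with an aldehyde on a quaternary carbon should give the (E)-trisubstituted enoate (ester trans to the oxetanyl group), which is the C5=C10 dienophile with C1 and C4 trans.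

Step 14
Reactants: 18 triene ester
Product: 19 (3S,3aS,7S,7aS)-3-Ar-4,7a-dimethyl-7-(3-methyloxetan-3-yl)-3a,6,7,7a-tetrahydro-2-benzofuran-1(3H)-one (trans-fused lactone; C11 = C3, C9 = C3a, C5 = C7, C10 = C7a)
Conditions: PhMe (0.005 M), BHT, 2,6-di-tert-butyl-4-methylpyridine (0.2 equiv), silylated sealed tube, 170–180 °C
Reagents that add atoms: none
Why: thermal, concerted but asynchronous [4+2] cycloaddition of the (E)-diene C6=C7–C8=C9 with the (E)-enoate C5=C10 forms C5–C6 and C9–C10 together; the closest known reaction type is the intramolecular Diels–Alder reaction of ester-tethered 1,3,8-nonatrienes (pentadienyl acrylates) that carry a stereocentre on the tether carbon and a substituent on the adjacent diene carbon. Ring B closes by the cycloaddition itself, and the five-membered lactone closes in the fused mode with the tether carbonyl exo, which gives the trans ring fusion. C5 and C10 follow suprafacially from the (E)-enoate (H-5 trans to CH3-15, the later trans-decalin), and C9 follows from the (E)-geometry of C8=C9 together with the exo tether (C11 cis to CH3-15). The absolute sense comes from C11: A(1,3) strain with the C8 methyl group holds H-11 in the diene plane, so the dienophile, tied to O-11, reaches only the diene face anti to the aryl group. The step needs exo-tether (trans) over endo-tether (cis) selectivity and one diene face; an endo-folded tether would clash with the C8 methyl group and would push the aryl group into the diene plane, and the oxetane ring keeps the quaternary C4, which must sit endo, compact. The C11 stereocentre and the lactone are helpers that are removed in steps 15–18.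

Step 15
Reactants: 19 trans-fused lactone
Product: 20 (3S,3aS,7S,7aS)-3-Ar-4,7a-dimethyl-7-(3-methyloxetan-3-yl)-1,3,3a,6,7,7a-hexahydro-2-benzofuran-1-ol (both anomers)
Conditions: i-Bu2AlH (1.2 equiv), CH2Cl2, −78 °C; aq. potassium sodium tartrate
Reagents that add atoms: none
Why: partial reduction of the lactone stops at the lactol because the aluminium hemiacetal is stable at −78 °C, and no other reducible group is present.

Step 16
Reactants: 20 lactol
Product: 21 (S)-Ar[(1S,5R,6S)-6-ethenyl-2,6-dimethyl-5-(3-methyloxetan-3-yl)cyclohex-2-en-1-yl]methanol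
Conditions: Ph3PCH3Br, KOtBu, THF, 0 → 60 °C
Reagents that add atoms: methyltriphenylphosphonium bromide (source of the CH2 group), C[P+](c1ccccc1)(c1ccccc1)c1ccccc1.[Br-]
Why: Wittig methylenation of the ring-opened hydroxy aldehyde form of the lactol turns C1 into the C1=C2 vinyl group and frees O-11 without touching a stereocentre.

Step 17
Reactants: 21 vinyl carbinol
Product: 23 O-{(S)-Ar[(1S,5R,6S)-6-ethenyl-2,6-dimethyl-5-(3-methyloxetan-3-yl)cyclohex-2-en-1-yl]methyl} S-methyl carbonodithioate, via sodium xanthate 22 (not isolated)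
Conditions: NaH, imidazole (cat.), THF, 0 °C; CS2; then MeI, 23 °C
Reagents that add atoms: carbon disulfide, S=C=S; iodomethane, CI
Why: xanthate formation on the only free hydroxyl prepares the Barton–McCombie deoxygenation.

Step 18
Reactants: 23 xanthate
Product: 24 deoxy compound: 21 with C11–H in place of C11–OH (C11 is now CH2; ring stereocentres unchanged)
Conditions: Bu3SnH, Et3B, air, PhMe, 23 °C
Reagents that add atoms: none
Why: Barton–McCombie radical deoxygenation through the benzylic C11 radical removes the helper oxygen, a radical path being chosen because a C11 cation could shift hydride from C9 and scramble that centre.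

Step 19
Reactants: 24 deoxy vinyl compound
Product: 26 iodide: 24 with CH2CH2I in place of the vinyl group, via alkylzirconocene chloride 25 (not isolated)
Conditions: Cp2Zr(H)Cl, THF, 23 °C; then I2, 0 °C
Reagents that add atoms: diiodine, II
Why: hydrozirconation puts zirconium on the terminal carbon (C2) of the only monosubstituted alkene, the trisubstituted C7=C8 bond being inert, and iodinolysis gives the primary iodide.

Step 20
Reactants: 26 iodide
Product: 28 (4R,5R,9S,10R)-11-Ar-drim-7-en-13-ol, via primary alkyllithium 27 (not isolated)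
Conditions: t-BuLi (2.1 equiv), Et2O–pentane, −78 °C; then BF3·OEt2, −78 → −30 °C; aq. NaHCO3
Reagents that add atoms: none
Why: Proposed new method: iodine–lithium exchange gives the primary alkyllithium at C2, which attacks one methylene of the BF3-activated oxetane in a 6-exo-tet SN2 step that closes ring A (C2–C3) and releases O-13 as the alkoxide; because the nucleophile must enter anti to the ring oxygen, the other oxetane methylene (C13) is held anti to C2 about C3–C4, that is equatorial in the chair transition state of the trans-decalin, so C4 should emerge with α-CH2OH and β-CH3 as in the target, the closest known reaction types being the BF3-promoted opening of oxetanes by organolithium reagents and anionic ring closures of the Parham and epoxynitrile kind.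

Step 21
Reactants: 28 decalin alcohol
Product: 29 phenol: 28 with the MOM ether cleaved (free C6'–OH)
Conditions: ZnBr2, n-PrSH, CH2Cl2, 0 °C
Reagents that add atoms: none
Why: Lewis acid/thiol cleavage of the phenolic MOM ether, conditions that should spare the TBS ether and the trisubstituted alkene.

Step 22
Reactants: 29 phenol
Product: 30 quinone monoketal: 4,4-dimethoxycyclohexa-2,5-dienone ring with the ketone at C6', the dimethyl ketal at C3', C11 on C1' and CH2OTBS on C4'
Conditions: PhI(OAc)2, MeOH, 0 °C
Reagents that add atoms: methanol, CO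
Why: oxidative dearomatisation of a para-methoxyphenol in methanol gives the monoketal regiospecifically, with the ketone at the former phenol carbon C6' and the ketal at C3'.

Step 23
Reactants: 30 quinone monoketal
Product: 31 (1'R,2'S)-epoxy ketone: C1'–C2' epoxide of 30 on the face it occupies in the target
Conditions: Ph3COOH, NaN(SiMe3)2, L-(+)-diisopropyl tartrate, PhMe, −60 °C
Reagents that add atoms: triphenylmethyl hydroperoxide, OOC(c1ccccc1)(c1ccccc1)c1ccccc1
Why: tartrate-mediated nucleophilic (Weitz–Scheffer type) epoxidation, in which the hydroperoxide anion can add only at C2', the one β-carbon that bears hydrogen (C4' is blocked by its CH2OTBS group), and the chiral sodium tartrate complex rather than the remote decalin selects the face.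

Step 24
Reactants: 31 epoxy ketone
Product: 32 (1'S,2'S,6'R)-epoxy alcohol: C6'–OH trans to the epoxide oxygen and cis to C11
Conditions: i-Bu2AlH, THF, −78 °C
Reagents that add atoms: none
Why: 1,2-reduction of the epoxy enone, in which hydride is expected to arrive on the epoxide face (aluminium bound to the epoxide oxygen, the other face shielded by the C11 methylene on the adjacent quaternary carbon), placing the hydroxyl trans to the epoxide.

Step 25
Reactants: 32 epoxy alcohol
Product: 33 Epoxypholamin A
Conditions: 48% aq. HF, MeCN, 0 → 20 °C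
Reagents that add atoms: water, O
Why: aqueous HF hydrolyses the dimethyl ketal to the C3' enone and cleaves the primary TBS ether in one operation, under conditions mild enough for the epoxy alcohol.

**Compound list**

1 | 2,5-dihydroxybenzaldehyde | O=Cc1cc(O)ccc1O | starting material
2 | 2-hydroxy-5-(methoxymethoxy)benzaldehyde | O=Cc1cc(OCOC)ccc1O | intermediate
3 | 2-methoxy-5-(methoxymethoxy)benzaldehyde | O=Cc1cc(OCOC)ccc1OC | intermediate
4 | 4-bromo-2-methoxy-5-(methoxymethoxy)benzaldehyde | O=Cc1cc(OCOC)c(Br)cc1OC | intermediate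
5 | [4-bromo-2-methoxy-5-(methoxymethoxy)phenyl]methanol | OCc1cc(OCOC)c(Br)cc1OC | intermediate
6 | {[4-bromo-2-methoxy-5-(methoxymethoxy)phenyl]methoxy}(tert-butyl)dimethylsilane (Ar–Br) | CC(C)(C)[Si](C)(C)OCc1cc(OCOC)c(Br)cc1OC | intermediate
7 | (2E)-3-methylpent-2-en-4-yn-1-ol | C#C/C(C)=C/CO | starting material
8 | (2E)-3-methylpenta-2,4-dien-1-ol | C=C/C(C)=C/CO | intermediate
9 | (2E)-3-methylpenta-2,4-dienal | C=C/C(C)=C/C=O | intermediate
10 | aryllithium Ar–Li (not isolated) | [Li]c1cc(OC)c(CO[Si](C)(C)C(C)(C)C)cc1OCOC | intermediate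
11 | rac-(2E)-1-Ar-3-methylpenta-2,4-dien-1-ol | C=C/C(C)=C/C(O)c1cc(OC)c(CO[Si](C)(C)C(C)(C)C)cc1OCOC | intermediate
12 | (2E)-1-Ar-3-methylpenta-2,4-dien-1-one | C=C/C(C)=C/C(=O)c1cc(OC)c(CO[Si](C)(C)C(C)(C)C)cc1OCOC | intermediate
13 | (1S,2E)-1-Ar-3-methylpenta-2,4-dien-1-ol | C=C/C(C)=C/[C@H](O)c1cc(OC)c(CO[Si](C)(C)C(C)(C)C)cc1OCOC | intermediate
14 | 2-(diethoxyphosphoryl)propanoic acid | CCOP(=O)(OCC)C(C)C(=O)O | starting material
15 | (1S,2E)-1-Ar-3-methylpenta-2,4-dien-1-yl 2-(diethoxyphosphoryl)propanoate | C=C/C(C)=C/[C@H](OC(=O)C(C)P(=O)(OCC)OCC)c1cc(OC)c(CO[Si](C)(C)C(C)(C)C)cc1OCOC | intermediate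
16 | (3-methyloxetan-3-yl)methanol | CC1(CO)COC1 | starting material
17 | 3-methyloxetane-3-carbaldehyde | CC1(C=O)COC1 | intermediate
18 | (1S,2E)-1-Ar-3-methylpenta-2,4-dien-1-yl (2E)-2-methyl-3-(3-methyloxetan-3-yl)prop-2-enoate | C=C/C(C)=C/[C@H](OC(=O)/C(C)=C/C1(C)COC1)c1cc(OC)c(CO[Si](C)(C)C(C)(C)C)cc1OCOC | intermediate
19 | (3S,3aS,7S,7aS)-3-Ar-4,7a-dimethyl-7-(3-methyloxetan-3-yl)-3a,6,7,7a-tetrahydro-2-benzofuran-1(3H)-one | CC1=CC[C@@H](C2(C)COC2)[C@]3(C)C(=O)O[C@H](c4cc(OC)c(CO[Si](C)(C)C(C)(C)C)cc4OCOC)[C@@H]13 | intermediate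
20 | lactol of 19 (both anomers at C1) | CC1=CC[C@@H](C2(C)COC2)[C@]3(C)C(O)O[C@H](c4cc(OC)c(CO[Si](C)(C)C(C)(C)C)cc4OCOC)[C@@H]13 | intermediate
21 | (S)-Ar[(1S,5R,6S)-6-ethenyl-2,6-dimethyl-5-(3-methyloxetan-3-yl)cyclohex-2-en-1-yl]methanol | CC1=CC[C@@H](C2(C)COC2)[C@](C)(C=C)[C@H]1[C@H](O)c1cc(OC)c(CO[Si](C)(C)C(C)(C)C)cc1OCOC | intermediate
22 | sodium O-alkyl xanthate of 21 (not isolated) | [Na+].CC1=CC[C@@H](C2(C)COC2)[C@](C)(C=C)[C@H]1[C@H](OC(=S)[S-])c1cc(OC)c(CO[Si](C)(C)C(C)(C)C)cc1OCOC | intermediate
23 | S-methyl xanthate of 21 | CC1=CC[C@@H](C2(C)COC2)[C@](C)(C=C)[C@H]1[C@H](OC(=S)SC)c1cc(OC)c(CO[Si](C)(C)C(C)(C)C)cc1OCOC | intermediate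
24 | deoxy compound: 21 with CH2 at C11 | CC1=CC[C@@H](C2(C)COC2)[C@](C)(C=C)[C@H]1Cc1cc(OC)c(CO[Si](C)(C)C(C)(C)C)cc1OCOC | intermediate
25 | alkylzirconocene chloride from 24, Zr on C2 (not isolated) | CC1=CC[C@@H](C2(C)COC2)[C@](C)(CC[Zr](Cl)(C2C=CC=C2)C2C=CC=C2)[C@H]1Cc1cc(OC)c(CO[Si](C)(C)C(C)(C)C)cc1OCOC | intermediate
26 | primary iodide: 24 with CH2CH2I on C10 | CC1=CC[C@@H](C2(C)COC2)[C@](C)(CCI)[C@H]1Cc1cc(OC)c(CO[Si](C)(C)C(C)(C)C)cc1OCOC | intermediate
27 | primary alkyllithium from 26 (not isolated) | CC1=CC[C@@H](C2(C)COC2)[C@](C)(CC[Li])[C@H]1Cc1cc(OC)c(CO[Si](C)(C)C(C)(C)C)cc1OCOC | intermediate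
28 | (4R,5R,9S,10R)-11-Ar-drim-7-en-13-ol (4β-CH3, 4α-CH2OH, 5α-H, 9α-H, 10β-CH3) | CC1=CC[C@H]2[C@](C)(CO)CCC[C@]2(C)[C@H]1Cc1cc(OC)c(CO[Si](C)(C)C(C)(C)C)cc1OCOC | intermediate
29 | phenol: 28 with free C6'–OH | CC1=CC[C@H]2[C@](C)(CO)CCC[C@]2(C)[C@H]1Cc1cc(OC)c(CO[Si](C)(C)C(C)(C)C)cc1O | intermediate
30 | quinone monoketal (C6' ketone, C3' dimethyl ketal) | CC1=CC[C@H]2[C@](C)(CO)CCC[C@]2(C)[C@H]1CC1=CC(OC)(OC)C(CO[Si](C)(C)C(C)(C)C)=CC1=O | intermediate
31 | (1'R,2'S)-epoxy ketone | CC1=CC[C@H]2[C@](C)(CO)CCC[C@]2(C)[C@H]1C[C@@]12O[C@@H]1C(OC)(OC)C(CO[Si](C)(C)C(C)(C)C)=CC2=O | intermediate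
32 | (1'S,2'S,6'R)-epoxy alcohol | CC1=CC[C@H]2[C@](C)(CO)CCC[C@]2(C)[C@H]1C[C@@]12O[C@@H]1C(OC)(OC)C(CO[Si](C)(C)C(C)(C)C)=C[C@H]2O | intermediate
33 | Epoxypholamin A | CC1=CC[C@H]2[C@](C)(CO)CCC[C@]2(C)[C@H]1C[C@@]12O[C@@H]1C(=O)C(CO)=C[C@H]2O | target

**Summary and risks**

Total step count: 25. Longest linear sequence: 22 steps (1–5, 8–11, 13–25).

Steps most likely to fail:

1. Step 20 (Proposed new method). What may go wrong: proton transfer from the benzylic C11 methylene to the alkyllithium before ring closure; substitution at the neopentyl-type oxetane carbon being so slow that BF3 consumes the organolithium; a boat-like closure eroding the selectivity at C4. The fallback uses known chemistry and gives up the control at C4. It sets out from 24: vinylmagnesium bromide with CuI (10 mol %) in THF opens the oxetane intermolecularly and should give the homoallylic alcohol F1 together with its C4 epimer F2, since the two diastereotopic methylenes are not expected to be well differentiated. Ring-closing metathesis with second-generation Grubbs catalyst, RuCl2(=CHPh)(H2IMes)(PCy3), joins the C10 vinyl and the C4 allyl groups to the dienes F3 and its C4 epimer F4, which are separated. Diimide (2-nitrobenzenesulfonylhydrazide, Et3N) should then saturate only the disubstituted C1=C2 bond of F3, and the route is rejoined at 28.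

2. Step 14. What may go wrong: ionisation or allylic transposition of the electron-rich benzylic dienyl ester at the temperature needed; too small a preference for the exo-tether mode because the quaternary oxetanyl carbon must take the endo position; slow cycloaddition of the trisubstituted dienophile. The fallback replaces the ester tether by a neutral, temporary silicon tether and sets out from 13 and 17. Aldehyde 17 and ethyl 2-(triphenylphosphoranylidene)propanoate give ethyl (2E)-2-methyl-3-(3-methyloxetan-3-yl)prop-2-enoate F5, which i-Bu2AlH reduces to (2E)-2-methyl-3-(3-methyloxetan-3-yl)prop-2-en-1-ol F6. Carbinol 13 is silylated with Ph2SiCl2 and imidazole and then with F6 to give the mixed diphenylsilylene acetal F7. Heating F7 in PhMe at about 190 °C should give, through the same A(1,3)-controlled exo-tether arrangement, the cycloadduct F8 with a seven-membered dioxasilepane in place of the lactone. K2CO3 in MeOH cleaves the silylene to the diol F9 without touching the TBS ether, and TEMPO/PhI(OAc)2 oxidises the primary alcohol, the hydroxy aldehyde closing and being oxidised further, so that the route is rejoined at lactone 19.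

3. Step 10. What may go wrong: poor discrimination between the aryl and the dienyl substituent of the ketone, giving low or reversed enantioselectivity that cannot be corrected later because the dienophile half is achiral. The fallback forms the C1'–C11 bond and the stereocentre together by catalytic enantioselective aryl transfer and sets out from 6 and 9. Bromide 6 and Mg in THF give the arylmagnesium bromide F10, which is mixed with Ti(OiPr)4 and a catalytic amount of the 3-(3,5-diphenylphenyl)-H8-BINOL antipode that delivers the (S)-alcohol, and then added to dienal 9 in CH2Cl2 at 0 °C; the route is rejoined at 13 without steps 8 and 9.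

**Further compounds**

F1 | step 20 | homoallylic alcohol: 24 with the oxetane opened to C4(CH3)(CH2OH)(CH2CH=CH2), C4 as in the target | CC1=CC[C@@H]([C@](C)(CO)CC=C)[C@](C)(C=C)[C@H]1Cc1cc(OC)c(CO[Si](C)(C)C(C)(C)C)cc1OCOC
F2 | step 20 | C4 epimer of F1 | CC1=CC[C@@H]([C@@](C)(CO)CC=C)[C@](C)(C=C)[C@H]1Cc1cc(OC)c(CO[Si](C)(C)C(C)(C)C)cc1OCOC
F3 | step 20 | 11-Ar-drima-1,7-dien-13-ol with the configuration of 28 | CC1=CC[C@H]2[C@](C)(CO)CC=C[C@]2(C)[C@H]1Cc1cc(OC)c(CO[Si](C)(C)C(C)(C)C)cc1OCOC
F4 | step 20 | C4 epimer of F3 | CC1=CC[C@H]2[C@@](C)(CO)CC=C[C@]2(C)[C@H]1Cc1cc(OC)c(CO[Si](C)(C)C(C)(C)C)cc1OCOC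
F5 | step 14 | ethyl (2E)-2-methyl-3-(3-methyloxetan-3-yl)prop-2-enoate | CCOC(=O)/C(C)=C/C1(C)COC1
F6 | step 14 | (2E)-2-methyl-3-(3-methyloxetan-3-yl)prop-2-en-1-ol | OC/C(C)=C/C1(C)COC1
F7 | step 14 | diphenyl{[(1S,2E)-1-Ar-3-methylpenta-2,4-dien-1-yl]oxy}{[(2E)-2-methyl-3-(3-methyloxetan-3-yl)prop-2-en-1-yl]oxy}silane | C=C/C(C)=C/[C@H](O[Si](c2ccccc2)(c2ccccc2)OC/C(C)=C/C2(C)COC2)c1cc(OC)c(CO[Si](C)(C)C(C)(C)C)cc1OCOC
F8 | step 14 | silicon-tethered cycloadduct: ring B fused to a 2,2-diphenyl-1,3-dioxa-2-silepane (C1H2–O–Si–O–C11), ring stereocentres as in 19 | CC1=CC[C@@H](C2(C)COC2)[C@]3(C)CO[Si](c2ccccc2)(c2ccccc2)O[C@H](c2cc(OC)c(CO[Si](C)(C)C(C)(C)C)cc2OCOC)[C@@H]13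
F9 | step 14 | diol: 21 with CH2OH in place of the vinyl group | CC1=CC[C@@H](C2(C)COC2)[C@](C)(CO)[C@H]1[C@H](O)c1cc(OC)c(CO[Si](C)(C)C(C)(C)C)cc1OCOC
F10 | step 10 | {4-[(tert-butyldimethylsilyloxy)methyl]-5-methoxy-2-(methoxymethoxy)phenyl}magnesium bromide | Br[Mg]c1cc(OC)c(CO[Si](C)(C)C(C)(C)C)cc1OCOC
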